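The rate constants are assumed.

Two questions stand on the board: how much target each of the flasks holds at the end, and how that row runs.

| setting | north-west | south-east | north-east | south |
|---|---|---|---|---|
| starting material | 0.067 M | 0.067 M | 0.067 M | 0.067 M |
| second substrate | 0.500 equiv | 0.500 equiv | 0.500 equiv | 0.500 equiv |
| reagent | 0.300 equiv | 1.00 equiv | 3.00 equiv | 8.00 equiv |
| free catalyst | 0.5 mol% | 0.5 mol% | 0.5 mol% | 0.5 mol% |
| time | 50 min | 50 min | 50 min | 50 min |

    starting material + free catalyst ⇌ catalyst intermediate A (K1 = 30 /M, k1 = 7.1 /M/s)
    reagent + catalyst intermediate A → free catalyst + target (k2 = 4.0 /M/s)
    second substrate + free catalyst ⇌ catalyst intermediate B (K3 = 2700 /M, k3 = 4.1 /M/s)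
    reagent + catalyst intermediate B → free catalyst + second product (k4 = 6.1 /M/s)
    target → over-reaction product (k5 = 3.0 × 10⁻⁴ /s)

- amount of target at the end, in percent of the starting material charged for north-west, south-east, north-east, south, in this order
- how the row runs (hardly changes / rises, then falls / falls, then rises / rises all the way / falls all the way)

- "hardly changes" means that all values lie within two and a half points (for a concentration: within two and a half percent of the largest)
- run time (north-west): 50 min

We watch the run in slow motion and look for the crossing at which control changes hands. In the first instants both substrates bind the free catalyst. With reagent as charged in the north-west flask, catalyst intermediate B goes on at 0.123 /s, far faster than its return at 0.00152 /s, so second substrate once bound costs reagent. Catalyst intermediate A is different: it falls back at 0.237 /s at any reagent level, while its forward rate grows with [reagent]. The two are equal at 0.0592 M, which is 0.883 equiv. We call this the crossing concentration, the [reagent] at which catalyst intermediate A goes on as fast as it falls back. The share of bound starting material that goes on is then [reagent]/([reagent] + crossing).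

The north-west flask starts at 0.0201 M reagent, which is less than the crossing. At the start it makes target 0.878 times as fast as second product, so we put its target below 0.140 of the starting material charged.

In the middle of a reagent-rich run, taking the catalyst as free, the starting material decays by a pseudo-first-order law whose constant is the binding rate constant times [catalyst] times that share. This gives 0.129 /min for the south flask and 0.110 /min for the north-east flask at its charged reagent.

Towards the end, over-reaction matters: target present from the start keeps 40.7% of itself over the run. Two first-order steps in series then give, as fractions of the starting material charged, 0.471 for the south flask and 0.481 for the north-east flask, which is more. The south-east flask is charged at 0.0670 M against a crossing of 0.0592 M, so we do not reckon it by this sum, and we expect it between the north-west and north-east flasks. So we commit to a row that rises, then falls.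

The forecast gave 4.5%, 30%, 50% and 47.5%, rises, then falls, holding that “a lot of target goes on to over-reaction product”. The flasks give 4.86%, 28.8%, 50.8% and 48.1%, rises, then falls, with the turn at 2.4 equiv.

In the north-west flask at 11.1 min, catalyst intermediate A falls back 6.8 times as fast as it goes on, which by the crossing puts reagent near 0.00871 M. In the south flask at 25.0 min, reagent stands at 0.444 M, or 7.51 times the crossing, and the binding constant times [starting material], cut by crossing/(crossing + [reagent]), gives catalyst intermediate A over free catalyst as 0.0129, where the flask reads 0.0129.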